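The bond on which the route rests is the ethano bridge between ring A (the 3-methoxyphenyl ring) and ring B (the 4-hydroxy-3-aryloxyphenyl ring). Both bridge carbons are benzylic, so the bond is made at the stilbene oxidation level. A Horner–Wadsworth–Emmons olefination joins a 3-methoxybenzyl phosphonate carbanion to the ring-B aldehyde carbon of a diaryl ether aldehyde that already carries rings B, C and D, with both phenols masked as benzyl ethers and the C/D bridge as an E-alkene. One final hydrogenation then saturates both alkenes and frees both phenols, so the olefination costs no extra step.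

Key step: step 3

Remark: the target has no stereocentre. The four starting materials (two benzylic diethyl phosphonates and two benzyloxy-substituted benzaldehydes) are taken as catalogue chemicals.

Step 1
Reactants: 1 diethyl (4-bromobenzyl)phosphonate; 2 3-(benzyloxy)benzaldehyde
Product: 3 (E)-1-(benzyloxy)-3-[2-(4-bromophenyl)ethenyl]benzene
Conditions: KOtBu (1.2 equiv), THF, 0 °C to rt
Reagents that add atoms: none
Why: Horner–Wadsworth–Emmons olefination of a non-enolisable aryl aldehyde with a benzylphosphonate carbanion should give the E-stilbene, and the aryl bromide and benzyl ether are inert to KOtBu at room temperature.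

Step 2
Reactants: 3 (E)-1-(benzyloxy)-3-[2-(4-bromophenyl)ethenyl]benzene; 4 4-(benzyloxy)-3-hydroxybenzaldehyde
Product: 5 4-(benzyloxy)-3-{4-[(E)-2-[3-(benzyloxy)phenyl]ethenyl]phenoxy}benzaldehyde
Conditions: CuI (10 mol%), picolinic acid (20 mol%), K3PO4 (2 equiv), DMSO, 90 °C, Ar
Reagents that add atoms: none
Why: Ullmann-type copper-catalysed O-arylation of a phenoxide with an aryl bromide should form the diaryl ether, since the picolinic acid system accepts ortho-substituted phenols and the non-enolisable aldehyde, stilbene and benzyl ethers are not touched.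

Step 3
Reactants: 5 4-(benzyloxy)-3-{4-[(E)-2-[3-(benzyloxy)phenyl]ethenyl]phenoxy}benzaldehyde; 6 diethyl (3-methoxybenzyl)phosphonate
Product: 7 1-(benzyloxy)-2-{4-[(E)-2-[3-(benzyloxy)phenyl]ethenyl]phenoxy}-4-[(E)-2-(3-methoxyphenyl)ethenyl]benzene
Conditions: KOtBu (1.3 equiv), THF, 0 °C to rt
Reagents that add atoms: none
Why: KOtBu deprotonates the benzylic CH2 of 6 and the phosphonate carbanion adds to the formyl carbon of 5; the β-oxido phosphonate closes to an oxaphosphetane that collapses by syn-elimination of diethyl phosphate, creating the C=C that becomes the A/B CH2–CH2 bond. The closest known reaction type is the Horner–Wadsworth–Emmons olefination of aryl aldehydes with benzylphosphonates, the standard entry to E-stilbenes. No ring is closed and no stereocentre is formed; the E geometry expected from reversible addition is convenient for handling but irrelevant to the target because the alkene is hydrogenated in step 4. The selectivity needed is chemoselectivity for the single aldehyde, which the substrate secures because 5 has no α-hydrogen, no second carbonyl and only base-stable benzyl ether, diaryl ether and stilbene functions.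

Step 4
Reactants: 7 1-(benzyloxy)-2-{4-[(E)-2-[3-(benzyloxy)phenyl]ethenyl]phenoxy}-4-[(E)-2-(3-methoxyphenyl)ethenyl]benzene
Product: 8 2-{4-[2-(3-hydroxyphenyl)ethyl]phenoxy}-4-[2-(3-methoxyphenyl)ethyl]phenol
Conditions: H2 (1 atm), 10% Pd/C, EtOAc–MeOH, rt
Reagents that add atoms: none
Why: Heterogeneous catalytic hydrogenation should saturate both stilbene alkenes and hydrogenolyse both aryl benzyl ethers in one operation, while the aryl methyl ether, the diaryl ether and the arenes are stable under these mild conditions.

Compound list
1 | diethyl (4-bromobenzyl)phosphonate | CCOP(=O)(Cc1ccc(Br)cc1)OCC | starting material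
2 | 3-(benzyloxy)benzaldehyde | O=Cc1cccc(OCc2ccccc2)c1 | starting material
3 | (E)-1-(benzyloxy)-3-[2-(4-bromophenyl)ethenyl]benzene | Brc1ccc(/C=C/c2cccc(OCc3ccccc3)c2)cc1 | intermediate
4 | 4-(benzyloxy)-3-hydroxybenzaldehyde | O=Cc1ccc(OCc2ccccc2)c(O)c1 | starting material
5 | 4-(benzyloxy)-3-{4-[(E)-2-[3-(benzyloxy)phenyl]ethenyl]phenoxy}benzaldehyde | O=Cc1ccc(OCc2ccccc2)c(Oc2ccc(/C=C/c3cccc(OCc4ccccc4)c3)cc2)c1 | intermediate
6 | diethyl (3-methoxybenzyl)phosphonate | CCOP(=O)(Cc1cccc(OC)c1)OCC | starting material
7 | 1-(benzyloxy)-2-{4-[(E)-2-[3-(benzyloxy)phenyl]ethenyl]phenoxy}-4-[(E)-2-(3-methoxyphenyl)ethenyl]benzene | COc1cccc(/C=C/c2ccc(OCc3ccccc3)c(Oc3ccc(/C=C/c4cccc(OCc5ccccc5)c4)cc3)c2)c1 | intermediate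
8 | 2-{4-[2-(3-hydroxyphenyl)ethyl]phenoxy}-4-[2-(3-methoxyphenyl)ethyl]phenol | COc1cccc(CCc2ccc(O)c(Oc3ccc(CCc4cccc(O)c4)cc3)c2)c1 | target

Total step count: 4
Longest linear sequence: 4 steps (1 → 2 → 3 → 4)

Steps most likely to fail

Step 2. The C–O coupling may stall because the phenoxide of 4 is hindered by its ortho benzyloxy group and made less nucleophilic by the formyl group, so protodebromination of 3 could compete with ether formation. The fallback sets out from 3 and reverses the roles in an oxidative coupling. Bromine–lithium exchange (n-BuLi, THF, −78 °C), quench with B(OiPr)3 and mild acidic work-up should give {4-[(E)-2-[3-(benzyloxy)phenyl]ethenyl]phenyl}boronic acid F1. A Chan–Lam–Evans coupling of this boronic acid with phenol 4 (Cu(OAc)2, pyridine, 4 Å molecular sieves, CH2Cl2, air, rt) should then form the diaryl ether at room temperature and come back to the route at 5.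

Step 3. Addition of the semi-stabilised carbanion to the electron-rich aldehyde (para-benzyloxy donor) may be slow, and the β-oxido phosphonate may not eliminate cleanly, leaving unreacted aldehyde or a hydroxy phosphonate. The fallback sets out from 5 and makes the same C–C bond by polar addition. 3-Methoxybenzylmagnesium chloride (THF, 0 °C) should give racemic 1-[4-(benzyloxy)-3-{4-[(E)-2-[3-(benzyloxy)phenyl]ethenyl]phenoxy}phenyl]-2-(3-methoxyphenyl)ethan-1-ol F2. Acid-catalysed dehydration of this doubly benzylic, para-alkoxy-activated carbinol (cat. p-TsOH, toluene, reflux, Dean–Stark) should then give the E-stilbene and come back to the route at 7.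

Step 4. Hydrogenolysis of the two benzyl ethers may lag behind alkene saturation if traces of copper or phosphorus from earlier steps poison the catalyst, giving partly debenzylated mixtures. The fallback sets out from 7 and separates the two tasks without a metal catalyst. Diimide reduction (TsNHNH2, NaOAc, THF–H2O, reflux) should saturate both alkenes to give 1-(benzyloxy)-2-{4-[2-[3-(benzyloxy)phenyl]ethyl]phenoxy}-4-[2-(3-methoxyphenyl)ethyl]benzene F3. Lewis-acid debenzylation with a cation scavenger (BCl3, pentamethylbenzene, CH2Cl2, −78 °C), which cleaves aryl benzyl ethers in preference to aryl methyl ethers, should then come back to the route at 8.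

Further compounds
F1 | step 2 | {4-[(E)-2-[3-(benzyloxy)phenyl]ethenyl]phenyl}boronic acid | OB(O)c1ccc(/C=C/c2cccc(OCc3ccccc3)c2)cc1
F2 | step 3 | racemic 1-[4-(benzyloxy)-3-{4-[(E)-2-[3-(benzyloxy)phenyl]ethenyl]phenoxy}phenyl]-2-(3-methoxyphenyl)ethan-1-ol | COc1cccc(CC(O)c2ccc(OCc3ccccc3)c(Oc3ccc(/C=C/c4cccc(OCc5ccccc5)c4)cc3)c2)c1
F3 | step 4 | 1-(benzyloxy)-2-{4-[2-[3-(benzyloxy)phenyl]ethyl]phenoxy}-4-[2-(3-methoxyphenyl)ethyl]benzene | COc1cccc(CCc2ccc(OCc3ccccc3)c(Oc3ccc(CCc4cccc(OCc5ccccc5)c4)cc3)c2)c1
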